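The cyclohexanone ring of the target is the benzene ring of benzoic acid. The decisive disconnection removes the C1–O and C2–O bonds together: a Rieske dioxygenase adds both oxygens to the ipso and ortho carbons of the flat, achiral arene in one operation, dearomatizing it and fixing C1 as S. The feature exploited is the six-membered carbocycle whose C1 is a tertiary carbinol carrying the one-carbon branch (later CH2OBz) and is flanked by oxygenated C2 and C6. The enzymatic C2 carbinol is later oxidized away to the ketone; C6, C5 and C4 are relayed from the C1 hydroxyl by directed epoxidation, anti opening at C5, a second directed epoxidation and reductive epoxy-ketone cleavage.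

Key step: step 1

Remarks on the chemistry:
- Ring atoms keep the target numbering throughout: C1 is the carbinol with the one-carbon branch, C2 the future carbonyl carbon, then C3 to C6. The α face is that of the C1–O bond, the β face that of the C1 branch.
- In step 1 the cells recycle NADH, so no stoichiometric by-product is counted.
- Dienes 2 to 7 can still aromatize by acid-induced loss of the C1 hydroxyl together with the C2 hydrogen, and can dimerize by Diels–Alder reaction. They are therefore kept neutral or basic, cold and dilute, and used promptly.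

Step 1
Reactants: 1 benzoic acid
Product: 2 (1S,2R)-1,2-dihydroxycyclohexa-3,5-diene-1-carboxylic acid (both hydroxyls α)
Conditions: whole cells of Ralstonia eutropha B9 (benzoate 1,2-dioxygenase, no diol dehydrogenase), 1 fed in portions, fructose, air, phosphate buffer pH 7.4, 30 °C; cells removed, pH 3 at 0 °C, EtOAc extraction
Reagents that add atoms: dioxygen, O=O
Why: The Rieske iron–sulfur cluster passes two electrons from NADH to a mononuclear non-heme iron centre, which binds O2 and transfers both oxygen atoms to C1 (ipso) and C2 (ortho) of the carboxylate-anchored benzoate on one face, so the cis-diol forms and the aromatic sextet is broken. This is arene cis-dihydroxylation by a ring-hydroxylating dioxygenase, here on the enzyme's native substrate. No ring is closed; the benzene ring becomes the cyclohexadiene that will be the carbocycle of the target. C1 (S) and C2 (R) are both set by the active site, which fixes the orientation of the carboxylate and so selects one of the two enantiotopic ortho carbons and one arene face. The selectivities needed are ipso,ortho regiochemistry and a single enantiomer, and both are those of the natural reaction. The strain lacks the diol dehydrogenase, so 2 should accumulate instead of being decarboxylated to catechol.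

Step 2
Reactants: 2 (1S,2R)-1,2-dihydroxycyclohexa-3,5-diene-1-carboxylic acid
Product: 3 methyl (1S,2R)-1,2-dihydroxycyclohexa-3,5-diene-1-carboxylate
Conditions: MeI, KHCO3, DMF, 0 °C → rt
Reagents that add atoms: iodomethane, CI
Why: Carboxylate O-alkylation (SN2 on iodomethane) under bicarbonate should leave the acid-labile dienediol and both stereocenters untouched.

Step 3
Reactants: 3 methyl (1S,2R)-1,2-dihydroxycyclohexa-3,5-diene-1-carboxylate
Product: 4 methyl (1S,2R)-2-(tert-butyldimethylsilyloxy)-1-hydroxycyclohexa-3,5-diene-1-carboxylate
Conditions: TBSCl, imidazole, DMF, 0 °C → rt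
Reagents that add atoms: tert-butyldimethylsilyl chloride, CC(C)(C)[Si](C)(C)Cl
Why: Imidazole-mediated silylation should cap only the secondary allylic C2 hydroxyl, because the tertiary C1 hydroxyl next to the ester is too hindered, and no stereocenter is touched.

Step 4
Reactants: 4 methyl (1S,2R)-2-(tert-butyldimethylsilyloxy)-1-hydroxycyclohexa-3,5-diene-1-carboxylate
Product: 5 dienediol silyl ether (C1-OH α, C1-CH2OH β, C2-OTBS α, C3=C4 and C5=C6)
Conditions: LiBH4, THF, 0 °C → rt; water quench
Reagents that add atoms: none
Why: Borohydride reduction of an ester activated by its neighbouring hydroxyl should give the primary alcohol without touching the diene or the silyl ether, and C1 keeps its geometry.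

Step 5
Reactants: 5 dienediol silyl ether; 6 benzoyl chloride
Product: 7 diene monobenzoate (C1-OH α free, C1-CH2OBz β, C2-OTBS α, C3=C4 and C5=C6)
Conditions: pyridine, CH2Cl2, −20 → 0 °C
Reagents that add atoms: benzoyl chloride (6), O=C(Cl)c1ccccc1
Why: Acylation of the primary hydroxyl is far faster than that of the tertiary C1 hydroxyl, so selective esterification should give the monobenzoate.

Step 6
Reactants: 7 diene monobenzoate
Product: 8 vinyl epoxide (α-oxirane across C5,C6 syn to the C1-OH; C3=C4 kept; C2-OTBS α)
Conditions: VO(acac)2 (5 mol %), t-BuOOH (in decane), CH2Cl2, 0 °C → rt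
Reagents that add atoms: tert-butyl hydroperoxide, CC(C)(C)OO
Why: In this vanadium-catalysed hydroxyl-directed epoxidation the C1 alkoxide binds the vanadium peroxide and delivers oxygen to the adjacent C5=C6 bond on its own α face, setting C5 and C6, while C3=C4 has no free allylic hydroxyl and its α face is covered by the silyl ether.

Step 7
Reactants: 8 vinyl epoxide
Product: 9 triol (C1-OH α, C6-OH α, C5-OH β, C2-OTBS α, C3=C4, CH2OBz)
Conditions: HClO4 (cat.), THF–H2O (3:1), 0 °C
Reagents that add atoms: water, O
Why: In this acid-catalysed epoxide hydrolysis water should attack the protonated vinyl oxirane at the allylic C5 from the β face with inversion (SN2-like, trans opening), so C6-OH stays α and cis to C1-OH while C5-OH becomes β; C6, next to the quaternary C1, is not attacked.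

Step 8
Reactants: 9 triol
Product: 10 C1,C6-O-isopropylidene ketal with free β C5-OH (C2-OTBS α, C3=C4)
Conditions: 2,2-dimethoxypropane, pyridinium p-toluenesulfonate (cat.), CH2Cl2, rt
Reagents that add atoms: 2,2-dimethoxypropane, COC(C)(C)OC
Why: Acid-catalysed transketalization should close the five-membered ketal only on the cis C1,C6 diol, since a trans-fused ketal across C5,C6 is strained, which leaves the allylic C5 hydroxyl free.

Step 9
Reactants: 10 C1,C6-O-isopropylidene ketal
Product: 11 epoxy alcohol (β-oxirane across C3,C4 syn to the C5-OH)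
Conditions: 3-chloroperoxybenzoic acid (mCPBA), CH2Cl2, 0 °C → rt
Reagents that add atoms: 3-chloroperoxybenzoic acid, OOC(=O)c1cccc(Cl)c1
Why: In this Henbest-type epoxidation the peracid is hydrogen-bonded to the allylic C5 hydroxyl and adds to C3=C4 on the β face, which is also the face away from the α silyl ether and the α ketal, setting C3 and C4.

Step 10
Reactants: 11 epoxy alcohol; 6 benzoyl chloride
Product: 12 C5 benzoate of the epoxy alcohol
Conditions: pyridine, 4-dimethylaminopyridine (cat.), CH2Cl2, 0 °C → rt
Reagents that add atoms: benzoyl chloride (6), O=C(Cl)c1ccccc1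
Why: Nucleophile-catalysed acylation of the only free hydroxyl should be clean, because a cis epoxy alcohol cannot undergo Payne rearrangement.

Step 11
Reactants: 12 C5 benzoate
Product: 13 C2 alcohol (C2-OH α, β-oxirane across C3,C4)
Conditions: HF·pyridine, excess pyridine, THF, 0 °C → rt
Reagents that add atoms: none
Why: Fluoride-induced Si–O cleavage in a pyridine-buffered, non-basic medium frees the C2 hydroxyl without forming an alkoxide, which should suppress both the Payne shift onto the trans C3,C4 oxirane and benzoate migration.

Step 12
Reactants: 13 C2 alcohol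
Product: 14 α,β-epoxy ketone (C2=O, β-oxirane across C3,C4)
Conditions: Dess–Martin periodinane, pyridine, CH2Cl2, 0 °C → rt
Reagents that add atoms: none
Why: Hypervalent iodine oxidation under neutral conditions should convert the hindered secondary carbinol into the ketone, and neither neighbour can epimerize because C1 is quaternary and C3 is locked in the oxirane.

Step 13
Reactants: 14 α,β-epoxy ketone
Product: 16 beta-hydroxy ketone acetonide, via alpha-phenylseleno beta-hydroxy ketone 15 (not isolated)
Conditions: (PhSe)2 (1.6 equiv), NaBH4 (3.0 equiv, limiting), EtOH, rt; AcOH; then 14 in THF, 0 °C → rt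
Reagents that add atoms: none
Why: In this organoselenium reduction of an epoxy ketone, phenylselenolate opens the oxirane at the α carbon C3, a second selenolate removes selenium to give the enolate, and protonation leaves C3 as CH2 with the C4 hydroxyl untouched and β; unlike a strong one-electron reductant the reagent cannot cleave the C1–O ketal bond on the other side of the ketone, and it spares both benzoates.

Step 14
Reactants: 16 β-hydroxy ketone acetonide
Product: 17 target, [(1S,2S,3R,4R)-3-(benzoyloxy)-1,2,4-trihydroxy-6-oxocyclohexyl]methyl benzoate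
Conditions: CF3CO2H–H2O (9:1), 0 °C → rt
Reagents that add atoms: none
Why: Acid-catalysed ketal hydrolysis releases the C1 and C6 hydroxyls, and at low temperature the β-hydroxy ketone should neither dehydrate nor suffer benzoate migration, so no stereocenter is touched.

Compound list
1 | benzoic acid | OC(=O)c1ccccc1 | starting material
2 | (1S,2R)-1,2-dihydroxycyclohexa-3,5-diene-1-carboxylic acid | OC(=O)[C@@]1(O)[C@H](O)C=CC=C1 | intermediate
3 | methyl (1S,2R)-1,2-dihydroxycyclohexa-3,5-diene-1-carboxylate | COC(=O)[C@@]1(O)[C@H](O)C=CC=C1 | intermediate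
4 | methyl (1S,2R)-2-(tert-butyldimethylsilyloxy)-1-hydroxycyclohexa-3,5-diene-1-carboxylate | COC(=O)[C@@]1(O)[C@H](O[Si](C)(C)C(C)(C)C)C=CC=C1 | intermediate
5 | dienediol silyl ether: C1-OH α, C1-CH2OH β, C2-OTBS α, C3=C4, C5=C6 | OC[C@@]1(O)[C@H](O[Si](C)(C)C(C)(C)C)C=CC=C1 | intermediate
6 | benzoyl chloride | O=C(Cl)c1ccccc1 | starting material
7 | diene monobenzoate: C1-OH α, C1-CH2OBz β, C2-OTBS α, C3=C4, C5=C6 | O=C(OC[C@@]1(O)[C@H](O[Si](C)(C)C(C)(C)C)C=CC=C1)c1ccccc1 | intermediate
8 | vinyl epoxide: α-oxirane across C5,C6 (syn to C1-OH), C3=C4, C2-OTBS α | O=C(OC[C@@]1(O)[C@H](O[Si](C)(C)C(C)(C)C)C=C[C@@H]2O[C@H]12)c1ccccc1 | intermediate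
9 | triol: C1-OH α, C6-OH α, C5-OH β, C2-OTBS α, C3=C4 | O=C(OC[C@@]1(O)[C@H](O[Si](C)(C)C(C)(C)C)C=C[C@@H](O)[C@@H]1O)c1ccccc1 | intermediate
10 | C1,C6-O-isopropylidene ketal with free β C5-OH, C2-OTBS α, C3=C4 | O=C(OC[C@@]1(OC(C)(C)O2)[C@H](O[Si](C)(C)C(C)(C)C)C=C[C@@H](O)[C@@H]12)c1ccccc1 | intermediate
11 | epoxy alcohol: β-oxirane across C3,C4 (syn to C5-OH), ketal and C2-OTBS α | O=C(OC[C@@]1(OC(C)(C)O2)[C@H](O[Si](C)(C)C(C)(C)C)[C@H]3O[C@H]3[C@@H](O)[C@@H]12)c1ccccc1 | intermediate
12 | C5 benzoate of 11 | O=C(OC[C@@]1(OC(C)(C)O2)[C@H](O[Si](C)(C)C(C)(C)C)[C@H]3O[C@H]3[C@@H](OC(=O)c4ccccc4)[C@@H]12)c1ccccc1 | intermediate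
13 | C2 alcohol: C2-OH α, β-oxirane across C3,C4, C5-OBz β, ketal | O=C(OC[C@@]1(OC(C)(C)O2)[C@H](O)[C@H]3O[C@H]3[C@@H](OC(=O)c4ccccc4)[C@@H]12)c1ccccc1 | intermediate
14 | α,β-epoxy ketone: C2=O, β-oxirane across C3,C4, C5-OBz β, ketal | O=C(OC[C@@]1(OC(C)(C)O2)C(=O)[C@H]3O[C@H]3[C@@H](OC(=O)c4ccccc4)[C@@H]12)c1ccccc1 | intermediate
15 | α-phenylseleno β-hydroxy ketone, not isolated: C3-SePh α, C4-OH β | O=C(OC[C@@]1(OC(C)(C)O2)C(=O)[C@H]([Se]c3ccccc3)[C@@H](O)[C@@H](OC(=O)c4ccccc4)[C@@H]12)c1ccccc1 | intermediate
16 | β-hydroxy ketone acetonide: C2=O, C3 H2, C4-OH β, C5-OBz β, C1,C6 ketal α | O=C(OC[C@@]1(OC(C)(C)O2)C(=O)C[C@@H](O)[C@@H](OC(=O)c4ccccc4)[C@@H]12)c1ccccc1 | intermediate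
17 | [(1S,2S,3R,4R)-3-(benzoyloxy)-1,2,4-trihydroxy-6-oxocyclohexyl]methyl benzoate (ring numbering used here: 1S,4R,5R,6S) | O=C(OC[C@@]1(O)C(=O)C[C@@H](O)[C@@H](OC(=O)c2ccccc2)[C@@H]1O)c1ccccc1 | target

Total step count: 14. Longest linear sequence: 14 steps (1 to 17); benzoyl chloride 6 enters twice.

Steps most likely to fail

Step 6, the first directed epoxidation. The Lewis-acidic vanadium peroxide may ionize the C1 carbinol of the still conjugated diene, which leads to aromatization. It may also bind the crowded tertiary hydroxyl so slowly that undirected oxidation of C3=C4 competes. The fallback sets out from 4 and rejoins at 8: the epoxidation is moved back to the ester stage, where the carboxyl group disfavours a cation at C1 and the α-hydroxy ester can chelate vanadium. VO(acac)2/t-BuOOH on 4 should give the methyl ester vinyl epoxide F1 (α-oxirane across C5,C6). LiBH4 in THF at −20 to 0 °C should then reduce the hydroxyl-activated ester in preference to the oxirane, giving the epoxy diol F2. Primary benzoylation with 6 (pyridine, −20 °C) returns to 8.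

Step 7, the hydrolytic opening. Under acid the opening may drift toward an allyl cation, so that water also adds at C3 (1,4-addition) or on the wrong face, eroding the regiochemistry and the C5 configuration. The fallback sets out from 8 and rejoins at 10: the opening is run as a metal-templated SN2 reaction. Ti(OiPr)4 binds the C1 hydroxyl and the oxirane and delivers chloroacetic acid to C5 with inversion, a known mode of opening 2,3-epoxy alcohols with carboxylic acids at the carbon remote from the carbinol. This gives the C5 chloroacetate diol F3. Ketalization as in step 8 gives the chloroacetate ketal F4. Thiourea/NaHCO3 in EtOH at 50 °C then removes only the chloroacetyl group, leaving the benzoate, and returns to 10.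

Step 13, the reductive opening. Back-side attack of the bulky selenolate at C3 may be slow, residual hydride may reduce the C2 ketone, or the new β-hydroxy ketone may eliminate. The fallback sets out from 14 and rejoins at 16: the two-electron nucleophilic opening is replaced by single-electron reduction with SmI2 (2.1 equiv, titrated) in THF–MeOH at −90 °C. The ketyl should fragment the strained C3–O bond much faster than the C1–O ketal bond, and MeOH protonates the samarium enolate. This path makes no new compound (none F0).

Further compounds
F1 | step 6 | methyl ester vinyl epoxide: α-oxirane across C5,C6, C1-OH α, C2-OTBS α, C3=C4 | COC(=O)[C@@]1(O)[C@H](O[Si](C)(C)C(C)(C)C)C=C[C@@H]2O[C@H]12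
F2 | step 6 | epoxy diol: C1-CH2OH β, C1-OH α, α-oxirane across C5,C6, C2-OTBS α, C3=C4 | OC[C@@]1(O)[C@H](O[Si](C)(C)C(C)(C)C)C=C[C@@H]2O[C@H]12
F3 | step 7 | C5 chloroacetate diol: C5-OC(O)CH2Cl β, C1-OH and C6-OH α, C2-OTBS α, C3=C4 | O=C(OC[C@@]1(O)[C@H](O[Si](C)(C)C(C)(C)C)C=C[C@@H](OC(=O)CCl)[C@@H]1O)c1ccccc1
F4 | step 7 | C5 chloroacetate C1,C6-O-isopropylidene ketal | O=C(OC[C@@]1(OC(C)(C)O2)[C@H](O[Si](C)(C)C(C)(C)C)C=C[C@@H](OC(=O)CCl)[C@@H]12)c1ccccc1
F0 | step 13 | none | none
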